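## Retrosynthetic overview

1. The last bond made joins the exocyclic vinyl CH of the butenolide to the methyl-bearing stereocentre: (E)-iodomethylene butenolide 23 + secondary iodide 18, by a one-pot I→Li→Zn→Pd stereoretentive Negishi coupling.
2. Enabling feature: across the exocyclic C=C of the enol lactone the ring oxygen and the side chain are anti, which is what anti-iodolactonisation of a (Z)-2-en-4-ynoic acid delivers as a vinyl iodide. The stereocentre is a plain CH(CH3) between that vinyl carbon and a CH2, with no heteroatom or β-leaving group, so its Li/Zn derivatives hold configuration.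
3. 23: Still–Gennari (Z)-enynoate, then acid 22, then 5-exo-dig iodolactonisation (step 12). This is the only ring built; both furan rings are bought intact.
4. 18: (R)-pent-4-yn-2-ol gives (E)-vinyl iodide 13; hydrozirconation/Negishi coupling with bis-furyl alkyne 9 sets the (4E,6E)-diene; Appel inversion gives the (S)-iodide.
5. 9: 3-furyllithium + 4-bromo-2-furaldehyde, ionic deoxygenation of the carbinol, Negishi alkylation at the furan bromide.

Key step: step 13

Remark: the target is read as the (E)-enol lactone (side chain anti to the ring oxygen) with (S) configuration at the methyl-bearing carbon; (R)-pent-4-yn-2-ol and the ethyl Still–Gennari propionate reagent 20 are taken as commercial.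

## Route

Step 1
Reactants: 1 3-bromofuran; 2 4-bromofuran-2-carbaldehyde
Product: 4 (4-bromofuran-2-yl)(furan-3-yl)methanol (racemic), via furan-3-yllithium 3 (not isolated)
Conditions: n-BuLi, THF, −78 °C; then 2, −78 °C; then H2O
Reagents that add atoms: none
Why: Bromine–lithium exchange at −78 °C gives the β-lithiofuran, which should add 1,2 to the aldehyde (organolithium carbonyl addition); the carbinol centre is racemic and is removed in step 2.

Step 2
Reactants: 4 (4-bromofuran-2-yl)(furan-3-yl)methanol
Product: 5 4-bromo-2-(furan-3-ylmethyl)furan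
Conditions: Et3SiH, CF3CO2H, CH2Cl2, −20 → 0 °C
Reagents that add atoms: none
Why: Ionic hydrogenation: the carbenium ion stabilised by both furans should be captured by silane hydride to give the methylene bridge, the C–Br bond being inert.

Step 3
Reactants: 6 pent-3-yn-1-ol
Product: 7 5-iodopent-2-yne
Conditions: I2, PPh3, imidazole, CH2Cl2, 0 °C → rt
Reagents that add atoms: iodine, II
Why: Appel iodination of a primary alcohol.

Step 4
Reactants: 7 5-iodopent-2-yne; 5 4-bromo-2-(furan-3-ylmethyl)furan
Product: 9 2-(furan-3-ylmethyl)-4-(pent-3-yn-1-yl)furan, via pent-3-yn-1-ylzinc iodide 8 (not isolated)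
Conditions: Zn dust, LiCl, THF, 40 °C; then 5, Pd(OAc)2 (2 mol%), SPhos (4 mol%), THF, rt → 50 °C
Reagents that add atoms: none
Why: LiCl-assisted zinc insertion into the primary iodide followed by sp3–sp2 Negishi coupling at the furan bromide; the internal alkyne and both furans tolerate the alkylzinc.

Step 5
Reactants: 10 (R)-pent-4-yn-2-ol
Product: 11 (R)-tert-butyldimethyl(pent-4-yn-2-yloxy)silane
Conditions: TBSCl, imidazole, DMF, rt
Reagents that add atoms: tert-butyldimethylsilyl chloride, CC(C)(C)[Si](C)(C)Cl
Why: Standard silylation of the secondary alcohol; the stereocentre is not touched.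

Step 6
Reactants: 11 (R)-tert-butyldimethyl(pent-4-yn-2-yloxy)silane
Product: 13 (R,E)-tert-butyl[(5-iodopent-4-en-2-yl)oxy]dimethylsilane, via (E)-alkenylzirconocene chloride 12 (not isolated)
Conditions: Cp2Zr(H)Cl, THF, rt; then I2, 0 °C
Reagents that add atoms: iodine, II
Why: syn-Hydrozirconation of the terminal alkyne with Schwartz reagent puts Zr at the terminus, and iodinolysis with retention should give the (E)-vinyl iodide.

Step 7
Reactants: 9 2-(furan-3-ylmethyl)-4-(pent-3-yn-1-yl)furan; 13 (R,E)-tert-butyl[(5-iodopent-4-en-2-yl)oxy]dimethylsilane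
Product: 16 tert-butyl{[(2R,4E,6E)-9-[5-(furan-3-ylmethyl)furan-3-yl]-6-methylnona-4,6-dien-2-yl]oxy}dimethylsilane, via (E)-2-alkenylzirconocene chloride 14 (not isolated), via (E)-2-alkenylzinc chloride 15 (not isolated)
Conditions: 9, Cp2Zr(H)Cl (slight excess), THF, 50 °C; ZnCl2, THF, 0 °C → rt; then 13, Pd(PPh3)4 (5 mol%), rt
Reagents that add atoms: none
Why: syn-Hydrozirconation of the 2-alkyne (Zr is expected to settle on the less hindered, methyl-bearing carbon under Zr–H equilibration), Zr→Zn transmetalation and Negishi coupling with retention at both alkenyl partners should give the (4E,6E)-diene.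

Step 8
Reactants: 16 the silyl ether from step 7
Product: 17 (2R,4E,6E)-9-[5-(furan-3-ylmethyl)furan-3-yl]-6-methylnona-4,6-dien-2-ol
Conditions: TBAF, THF, 0 °C → rt; then H2O
Reagents that add atoms: none
Why: Fluoride desilylation under non-acidic conditions that spare the furans and the diene.

Step 9
Reactants: 17 (2R,4E,6E)-9-[5-(furan-3-ylmethyl)furan-3-yl]-6-methylnona-4,6-dien-2-ol
Product: 18 4-[(3E,5E,8S)-8-iodo-4-methylnona-3,5-dien-1-yl]-2-(furan-3-ylmethyl)furan
Conditions: I2, PPh3, N-methylimidazole, CH2Cl2, −10 °C, dark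
Reagents that add atoms: iodine, II
Why: Appel iodination: SN2 displacement of the alkoxyphosphonium by iodide with inversion should turn the (R)-carbinol into the (S)-iodide.

Step 10
Reactants: 19 3-(trimethylsilyl)prop-2-ynal; 20 ethyl 2-[bis(2,2,2-trifluoroethoxy)phosphoryl]propanoate
Product: 21 ethyl (2Z)-2-methyl-5-(trimethylsilyl)pent-2-en-4-ynoate
Conditions: 20, KHMDS, 18-crown-6, THF, −78 °C; then 19, −78 °C
Reagents that add atoms: none
Why: Still–Gennari olefination: the trifluoroethyl phosphonate under dissociating conditions should give the kinetic (Z)-trisubstituted enoate, ester cis to the alkynyl group.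

Step 11
Reactants: 21 ethyl (2Z)-2-methyl-5-(trimethylsilyl)pent-2-en-4-ynoate
Product: 22 (2Z)-2-methylpent-2-en-4-ynoic acid
Conditions: LiOH, THF/MeOH/H2O, 0 °C → rt; then 1 M HCl to pH 3, 0 °C
Reagents that add atoms: lithium hydroxide, [Li+].[OH-]
Why: Saponification; hydroxide in methanol also cleaves the C(sp)–Si bond, and the (Z)-geometry of the enoate is not affected.

Step 12
Reactants: 22 (2Z)-2-methylpent-2-en-4-ynoic acid
Product: 23 (5E)-5-(iodomethylene)-3-methylfuran-2(5H)-one
Conditions: I2, NaHCO3, MeCN, 0 °C → rt, dark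
Reagents that add atoms: iodine, II
Why: Iodolactonisation closes the butenolide by 5-exo-dig anti attack of the carboxylate on the iodonium-activated terminal alkyne, so O and I end up trans across the exocyclic alkene ((E)-iodide); any (E)-acid from step 10 cannot cyclise and is removed by base extraction.

Step 13
Reactants: 18 4-[(3E,5E,8S)-8-iodo-4-methylnona-3,5-dien-1-yl]-2-(furan-3-ylmethyl)furan; 23 (5E)-5-(iodomethylene)-3-methylfuran-2(5H)-one
Product: 26 (5E)-5-[(2S,4E,6E)-9-[5-(furan-3-ylmethyl)furan-3-yl]-2,6-dimethylnona-4,6-dien-1-ylidene]-3-methylfuran-2(5H)-one, via secondary alkyllithium 24 (not isolated), via mixed secondary dialkylzinc 25 (not isolated)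
Conditions: t-BuLi (2.2 equiv), pentane/Et2O, −100 °C, inverse addition of 18; then Me3SiCH2ZnBr·LiBr, THF, −100 → −30 °C; then 23, Pd2I2(Pt-Bu3)2 (3 mol%), −25 °C → rt, dark
Reagents that add atoms: none
Why: Inverse addition of 18 to t-BuLi at −100 °C effects iodine–lithium exchange with retention to give 24, which is trapped within seconds by Me3SiCH2ZnBr·LiBr (retention) as the dialkylzinc 25 carrying a non-transferable Me3SiCH2 group; oxidative addition of Pd(0) into the C–I bond of 23, transmetalation of the secondary alkyl group and reductive elimination then form the bond between the exocyclic vinyl carbon and the stereocentre. The closest known reaction type is the stereoretentive Pd-catalysed Negishi cross-coupling of configurationally defined, non-stabilised secondary alkylzincs, made by this same exchange/transmetalation sequence, with alkenyl iodides. No ring is closed in this step. No new stereocentre is created: the (S) centre is inherited from (R)-pent-4-yn-2-ol through one inversion (step 9) and three retentive events here, and the (E) geometry of the enol lactone is inherited from the anti-iodolactonisation because oxidative addition and reductive elimination both retain alkenyl configuration. The selectivities needed are retention at the secondary carbon (secured by the absence of any α-heteroatom, acidifying or β-leaving group there, the −100 °C exchange with immediate zinc trapping, and the bulky t-Bu3P–Pd catalyst, which should let reductive elimination outrun β-hydride elimination) and chemoselectivity for the vinyl iodide over the lactone carbonyl and the conjugated acceptor (secured by the low nucleophilicity of a dialkylzinc). The furans and the diene carry nothing that reacts with an organozinc, so only the brief organolithium stage has to be kept cold and short.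

## Compound list

1 | 3-bromofuran | Brc1ccoc1 | starting material
2 | 4-bromofuran-2-carbaldehyde | O=Cc1cc(Br)co1 | starting material
3 | furan-3-yllithium (not isolated) | [Li]c1ccoc1 | intermediate
4 | (4-bromofuran-2-yl)(furan-3-yl)methanol (racemic) | OC(c1cc(Br)co1)c1ccoc1 | intermediate
5 | 4-bromo-2-(furan-3-ylmethyl)furan | Brc1coc(Cc2ccoc2)c1 | intermediate
6 | pent-3-yn-1-ol | CC#CCCO | starting material
7 | 5-iodopent-2-yne | CC#CCCI | intermediate
8 | pent-3-yn-1-ylzinc iodide (not isolated) | CC#CCC[Zn]I | intermediate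
9 | 2-(furan-3-ylmethyl)-4-(pent-3-yn-1-yl)furan | CC#CCCc1coc(Cc2ccoc2)c1 | intermediate
10 | (R)-pent-4-yn-2-ol | C[C@@H](O)CC#C | starting material
11 | (R)-tert-butyldimethyl(pent-4-yn-2-yloxy)silane | C[C@@H](O[Si](C)(C)C(C)(C)C)CC#C | intermediate
12 | chlorobis(cyclopentadienyl)[(1E,4R)-4-(tert-butyldimethylsilyloxy)pent-1-en-1-yl]zirconium (not isolated) | C[C@@H](O[Si](C)(C)C(C)(C)C)C/C=C/[Zr](Cl)(C1C=CC=C1)C1C=CC=C1 | intermediate
13 | (R,E)-tert-butyl[(5-iodopent-4-en-2-yl)oxy]dimethylsilane | C[C@@H](O[Si](C)(C)C(C)(C)C)C/C=C/I | intermediate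
14 | chlorobis(cyclopentadienyl)[(2E)-5-[5-(furan-3-ylmethyl)furan-3-yl]pent-2-en-2-yl]zirconium (not isolated) | C/C(=C\CCc1coc(Cc2ccoc2)c1)[Zr](Cl)(C1C=CC=C1)C1C=CC=C1 | intermediate
15 | chloro[(2E)-5-[5-(furan-3-ylmethyl)furan-3-yl]pent-2-en-2-yl]zinc (not isolated) | C/C(=C\CCc1coc(Cc2ccoc2)c1)[Zn]Cl | intermediate
16 | tert-butyl{[(2R,4E,6E)-9-[5-(furan-3-ylmethyl)furan-3-yl]-6-methylnona-4,6-dien-2-yl]oxy}dimethylsilane | C[C@@H](O[Si](C)(C)C(C)(C)C)C/C=C/C(C)=C/CCc1coc(Cc2ccoc2)c1 | intermediate
17 | (2R,4E,6E)-9-[5-(furan-3-ylmethyl)furan-3-yl]-6-methylnona-4,6-dien-2-ol | C[C@@H](O)C/C=C/C(C)=C/CCc1coc(Cc2ccoc2)c1 | intermediate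
18 | 4-[(3E,5E,8S)-8-iodo-4-methylnona-3,5-dien-1-yl]-2-(furan-3-ylmethyl)furan | C[C@H](I)C/C=C/C(C)=C/CCc1coc(Cc2ccoc2)c1 | intermediate
19 | 3-(trimethylsilyl)prop-2-ynal | C[Si](C)(C)C#CC=O | starting material
20 | ethyl 2-[bis(2,2,2-trifluoroethoxy)phosphoryl]propanoate | CCOC(=O)C(C)P(=O)(OCC(F)(F)F)OCC(F)(F)F | starting material
21 | ethyl (2Z)-2-methyl-5-(trimethylsilyl)pent-2-en-4-ynoate | CCOC(=O)/C(C)=C\C#C[Si](C)(C)C | intermediate
22 | (2Z)-2-methylpent-2-en-4-ynoic acid | OC(=O)/C(C)=C\C#C | intermediate
23 | (5E)-5-(iodomethylene)-3-methylfuran-2(5H)-one | CC1=C/C(=C\I)OC1=O | intermediate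
24 | secondary alkyllithium from 18, C–Li in place of C–I with the same spatial arrangement (not isolated) | C[C@H]([Li])C/C=C/C(C)=C/CCc1coc(Cc2ccoc2)c1 | intermediate
25 | [(2S,4E,6E)-9-[5-(furan-3-ylmethyl)furan-3-yl]-6-methylnona-4,6-dien-2-yl](trimethylsilylmethyl)zinc (not isolated) | C[C@H]([Zn]C[Si](C)(C)C)C/C=C/C(C)=C/CCc1coc(Cc2ccoc2)c1 | intermediate
26 | (5E)-5-[(2S,4E,6E)-9-[5-(furan-3-ylmethyl)furan-3-yl]-2,6-dimethylnona-4,6-dien-1-ylidene]-3-methylfuran-2(5H)-one | CC1=C/C(=C\[C@@H](C)C/C=C/C(C)=C/CCc2coc(Cc3ccoc3)c2)OC1=O | target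

## Summary and risks

Total step count: 13. Longest linear sequence: 7 steps (steps 1, 2, 4, 7, 8, 9, 13).

Steps most likely to fail:

**Step 13.** Proton transfer from the furan α-positions or the bis-heteroaryl CH2 to t-BuLi or to the secondary alkyllithium, 3-exo cyclisation of the homoallylic lithium onto the diene, or partial loss of configuration before zinc trapping would erode yield or stereochemical integrity. The fallback moves the stereoretentive sp3–sp2 coupling to a furan-free, diene-free iodide and closes the bond between the two alkenes last; it sets out from 23 (and from 9 for the zinc reagent) and comes back at 26. Commercial (R)-butane-1,3-diol is silylated at the primary hydroxyl (TBSCl, imidazole) to (R)-4-[(tert-butyldimethylsilyl)oxy]butan-2-ol F1. Appel iodination with inversion gives (S)-tert-butyl(3-iodobutoxy)dimethylsilane F2. The same I→Li→Zn→Pd sequence with 23 gives (5E)-5-[(2S)-4-[(tert-butyldimethylsilyl)oxy]-2-methylbutylidene]-3-methylfuran-2(5H)-one F3. HF·pyridine frees (5E)-5-[(2S)-4-hydroxy-2-methylbutylidene]-3-methylfuran-2(5H)-one F4, and Dess–Martin oxidation gives (3S)-3-methyl-4-[(2E)-4-methyl-5-oxofuran-2(5H)-ylidene]butanal F5, whose stereocentre is β to the carbonyl and not epimerisable. Takai olefination (CrCl2, CHI3) gives (5E)-5-[(2S,4E)-5-iodo-2-methylpent-4-en-1-ylidene]-3-methylfuran-2(5H)-one F6, and Negishi coupling of F6 with alkenylzinc 15 (made from 9 as in step 7) gives 26.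

**Step 9.** Ionisation of the oxyphosphonium with participation of the homoallylic diene (retention or skeletal shift), iodide–iodide exchange eroding configuration, or elimination to the conjugated triene may compete with clean SN2 inversion. The fallback installs the C–I bond before the diene exists; it sets out from 13 and comes back at 18. TBAF converts 13 into (R,E)-5-iodopent-4-en-2-ol F7. Appel iodination with inversion, now on a simple carbinol whose only alkene is an electron-poor vinyl iodide, gives (S,E)-1,4-diiodopent-1-ene F8. Pd(PPh3)4-catalysed Negishi coupling with alkenylzinc 15 (from 9), which should engage only the alkenyl C–I bond, gives 18.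

**Step 2.** Acid-induced oligomerisation or ring opening of the furans through the difuryl carbenium ion may outcompete hydride capture. The fallback avoids any cation; it sets out from 2 and comes back at 5. Condensation of 2 with tosylhydrazide gives N'-[(E)-(4-bromofuran-2-yl)methylidene]-4-methylbenzenesulfonohydrazide F9. Its metal-free reductive coupling with furan-3-ylboronic acid (K2CO3, dioxane, 110 °C; diazo formation, 1,2-boron-to-carbon shift, protodeboronation) gives 5 with the C–Br bond untouched.

## Further compounds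

F1 | step 13 | (R)-4-[(tert-butyldimethylsilyl)oxy]butan-2-ol | C[C@@H](O)CCO[Si](C)(C)C(C)(C)C
F2 | step 13 | (S)-tert-butyl(3-iodobutoxy)dimethylsilane | C[C@H](I)CCO[Si](C)(C)C(C)(C)C
F3 | step 13 | (5E)-5-[(2S)-4-[(tert-butyldimethylsilyl)oxy]-2-methylbutylidene]-3-methylfuran-2(5H)-one | CC1=C/C(=C\[C@@H](C)CCO[Si](C)(C)C(C)(C)C)OC1=O
F4 | step 13 | (5E)-5-[(2S)-4-hydroxy-2-methylbutylidene]-3-methylfuran-2(5H)-one | CC1=C/C(=C\[C@@H](C)CCO)OC1=O
F5 | step 13 | (3S)-3-methyl-4-[(2E)-4-methyl-5-oxofuran-2(5H)-ylidene]butanal | CC1=C/C(=C\[C@@H](C)CC=O)OC1=O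
F6 | step 13 | (5E)-5-[(2S,4E)-5-iodo-2-methylpent-4-en-1-ylidene]-3-methylfuran-2(5H)-one | CC1=C/C(=C\[C@@H](C)C/C=C/I)OC1=O
F7 | step 9 | (R,E)-5-iodopent-4-en-2-ol | C[C@@H](O)C/C=C/I
F8 | step 9 | (S,E)-1,4-diiodopent-1-ene | C[C@H](I)C/C=C/I
F9 | step 2 | N'-[(E)-(4-bromofuran-2-yl)methylidene]-4-methylbenzenesulfonohydrazide | Cc1ccc(cc1)S(=O)(=O)N/N=C/c1cc(Br)co1
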